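The level of 68.6 % target, read in the epsilon run at 25.0 h, was the number I started from.

| setting | epsilon | zeta | south-west | north-east | south | west |
|---|---|---|---|---|---|---|
| starting material | 0.050 M | 0.050 M | 0.050 M | 0.050 M | 0.050 M | 0.050 M (fed, over 32.0 h) |
| partner | 1.5 equiv | 0.75 equiv | 1.50 equiv (fed, over 32.0 h) | 1.50 equiv | 1.50 equiv | 1.50 equiv |
| precatalyst | 1 mol% | 1 mol% | 1 mol% | 1 mol% | 1 mol% | 1 mol% |
| remark | run made earlier | run made earlier | a stirred flask in which partner is dosed at a steady rate over 32.0 h without added volume, worked up at 40 h | everything together in a closed stirred flask, run for 40 h | a single well-mixed tank run continuously and read at steady state, 40 h in it on average | all but starting material at the start; starting material goes in evenly over 32.0 h, the run ends at 40 h |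
| time |  |  | 40 h | 40 h |  | 40 h |

| run | time / h | target / % |
|---|---|---|
| epsilon | 2.00 | 21.0 |
| epsilon | 4.00 | 38.0 |
| epsilon | 10.0 | 68.1 |
| epsilon | 25.0 | 68.6 |
| zeta | 1.00 | 6.0 |
| zeta | 2.00 | 11.9 |
| zeta | 5.00 | 25.3 |
| zeta | 12.0 | 41.5 |

(scatter of a reading: 0.5 percentage points)

- the stated concentrations are those of everything mixed, before any reaction; amounts are the same in each set-up
- the earlier runs were read with a standard deviation of 0.5 percentage points
- steps under discussion: catalyst intermediate C -> catalyst intermediate D; catalyst intermediate D -> free catalyst + target; catalyst intermediate B -> by-product + catalyst intermediate C; target + free catalyst <-> isomer of the product + free catalyst; starting material + catalyst intermediate A -> catalyst intermediate B; partner + precatalyst -> free catalyst + spent reagent; partner + free catalyst -> catalyst intermediate A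
- the feed brings no volume worth counting
- the earlier runs were made in a closed, stirred flask

1. the set-up with the highest amount of target at the outlet or at the end, in percent of the starting material put in ("none" if the first two lie within 2 percentage points) (south-west / north-east / south / west / none)
2. amount of target at the outlet or at the end, in percent of the starting material put in, south-west
3. amount of target at the outlet or at the end, in percent of the starting material put in, north-east
4. amount of target at the outlet or at the end, in percent of the starting material put in, south
5. amount of target at the outlet or at the end, in percent of the starting material put in, west

I drew the epsilon curve first, since north-east repeats its recipe. It starts at a slope of 0.105 h⁻¹ of the charge, against 0.0600 h⁻¹ in the zeta run. That reading ratio of 1.75, beside a partner ratio of 2.00, let me take the rate as roughly following partner. The tangent meets the level at a knee of 6.53 h, and the reading at 10.0 h already lies within 0.5 percentage points of the level.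

Then I asked whether each set-up reaches that level. In west, starting material enters at 0.0312 h⁻¹, less than the starting slope, and the last of it has 8.00 h, longer than the knee. In south-west, partner reaches one equivalent at 21.3 h, well inside the dosing. The south tank, holding 40 h on average, must deliver 0.0250 h⁻¹ of the charge, and with partner down to its excess the slope falls to 0.0350 h⁻¹, still above that figure.

What height the level has in each was my assumption. I read the missing part of the charge as isomer of the product, formed through the reversible step under discussion. Target over the rest of the charge then stands at 2.18, the stop ratio, or 0.338 in powers of ten. I took this ratio to be independent of feeding, so I wrote about 68.6 % for each set-up, slightly less for the tank, and "none" for the best.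

The forecast differed: 56 % for south-west, 68.5 % for north-east, 57 % for south, 76 % for west and west as best, with the words “excess partner holds much catalyst as A while starting material is scarce, so less isomerisation”.

The simulation gave 67.9 % for south-west, 68.9 % for north-east, 67.5 % for south and 68.9 % for west, so the best is none.

    catalyst intermediate C → catalyst intermediate D (k = 1.40 min⁻¹)
    catalyst intermediate D → free catalyst + target (k = 9.30 min⁻¹)
    catalyst intermediate B → by-product + catalyst intermediate C (k = 1.30 min⁻¹)
    target + free catalyst ⇌ isomer of the product + free catalyst, rate k4*[free catalyst]*[target] forward; the back reaction follows from the equilibrium constant (K = 0.500, k = 16.0 L mol⁻¹ min⁻¹)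
    starting material + catalyst intermediate A → catalyst intermediate B (k = 77.0 L mol⁻¹ min⁻¹)
    partner + precatalyst → free catalyst + spent reagent (k = 1.60 L mol⁻¹ min⁻¹)
    partner + free catalyst → catalyst intermediate A (k = 6.10 L mol⁻¹ min⁻¹)

The constant with which target and isomer of the product relax towards each other stands 7.87 times above the constant with which partner takes up free catalyst. The equilibrium ratio of target to isomer of the product is 2.00, beside my stop ratio of 2.18, and west stood at 68.9 % at 400 h as well, above the equilibrium share of 66.7 %: kinetic control, not thermodynamic. In west, the share my stop ratio gives lies 0.30 points below the 68.9 % found. In the south tank, with 1.63 % of the starting material left, it gives 67.4 %, and the tank stood at 67.5 %.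

(Readings and results are simulated for substances that don't exist, noise included.)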